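(The numbers in the tables stem from a simulated flask on assumed constants; noise was put on by code.)

Two readings on a falling curve cannot say by what law it falls, and the maple run offers little more: a peak read at 29.9% of the charged substrate at 1.33 min, and two readings after it. Yet the flasks below have to be followed out to 40 min.

| flask | substrate | reagent | temperature | remark | time |
|---|---|---|---|---|---|
| maple | 0.075 M | 0.060 M | 20 °C | run made earlier |  |
| north-west | 0.050 M | 0.0600 M | 20 °C |  | 40 min |
| north-east | 0.050 M | 0.0600 M | 5 °C |  | 40 min |
| south-west | 0.050 M | 0.0600 M |  | at 20 °C until 8.0 min, from then on at 5 °C | 40 min |

maple run (percent of the substrate charged)

| time / min | target / % |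
|---|---|
| 0.667 | 27.4 |
| 1.33 | 29.9 |
| 3.00 | 24.4 |
| 8.00 | 14.1 |

(readings scatter by 0.3 percentage points)

* the flask with the highest amount of target, in percent of the substrate charged ("all alike" if they lie within 1.5 percentage points) (north-west / north-east / south-west / all alike)
* final target, as a percentage of the substrate charged, in north-west
* final target, as a percentage of the substrate charged, in north-east
* final target, as a percentage of the substrate charged, in south-west

The first chemist holds that target drains by a constant fraction per minute, a first-order loss, and points to the constant read from the peak to the next reading, 0.122 /min, and the one read after it, 0.110 /min, which lie close together; from the fraction read at 8.00 min this carries north-west to 0.422% at 40 min. The second chemist answers that if target is lost by meeting by-product, and the two are made together in one step, they fall together, the loss goes as the square of what stands, and the reciprocal of the target fraction climbs at a steady pace. Between the last two maple readings that pace is 0.599 /min, the reciprocal clock of a second-order decay, and from the same start it carries north-west to 3.81%. Both borrow the maple start although north-west holds less substrate, a risk they share.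

My own reckoning is the second chemist's: with the clock taken 3 times slower at 5 °C, which is a guess, it gives north-east 9.04% from the maple peak and south-west 7.42% from the maple reading at the time of the change, so north-east stands above south-west and south-west above north-west.

The forecast has figures of its own: north-east holds most, with 6% in north-west, 17% in north-east and 12% in south-west, all higher than mine, on the ground that the “falling by-product lets the equilibrium feed more target”.

The simulation gives north-east as the richest flask, with 4.47% in north-west, 13.1% in north-east and 9.32% in south-west, and north-east leads south-west by 3.8 percentage points, wider than the margin of 1.5 points.

    target ⇌ isomer of the product (K = 1.50, k = 8.40 × 10⁻⁴ /s, Ea = 78.0 kJ/mol, ΔH = −9.00 kJ/mol)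
    substrate + reagent ⇌ target + by-product (K = 0.550, k = 0.230 /M/s, Ea = 41.0 kJ/mol, ΔH = −26.0 kJ/mol)
    target + by-product → side product (k = 0.200 /M/s, Ea = 47.0 kJ/mol)
    (constants at 20 °C)

In north-west the target fraction goes from 8.52% at 20.0 min to 4.47% at 40.0 min, so its reciprocal climbs at 0.533 /min, near the clock of 0.599 /min, while the first-order figure of 0.422% lies far below the flask; that view keeps the span of the maple readings, where its constants lay together. Running the clock back from the half-time state of north-west to the same flask read at 15 min gives 11.4%, and that flask holds 11.3% target.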